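Numbering: C1 is the lactone carbonyl, C7 the O-bearing CH of the eight-membered lactone ring, C8–C10 the cyclopropane, C11 and C14 the carbinols. Everything rests on C7–C8, where an oxygenated sp3 carbon meets a cyclopropane carbon that can carry boron. (−)-Sparteine-mediated lithiation of the acyclic C1–C7 (Z)-homoallylic carbamate gives a chiral carbenoid, which captures the complete C8–C22 trans-cyclopropyl pinacol boronate. The 1,2-metallate rearrangement joins both halves, creates C7 under reagent control and retains C8, and oxidation converts boron into the future lactone oxygen. The precursor therefore contains no lactone: the ring is closed afterwards by lactonisation of the (Z)-seco acid.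

Key step: step 16

Assumption: (−)-sparteine, (−)-Ipc2B(allyl), (−)-MIB and the (4S,5S)-dioxaborolane ligand are taken as purchasable reagents. Target numbering (C1–C22) is used for all fragments. Bpin = 4,4,5,5-tetramethyl-1,3,2-dioxaborolan-2-yl, Cb = C(O)N(iPr)2.

Step 1
Reactants: 1 (Z)-hex-3-en-1-ol
Product: 2 (Z)-1-iodohex-3-ene
Conditions: I2, PPh3, imidazole, CH2Cl2, 0 °C → rt
Reagents that add atoms: iodine, II
Why: Appel-type iodination should replace the activated primary hydroxyl by SN2 and leave the Z-alkene (future C19=C20) untouched.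

Step 2
Reactants: 2 (Z)-1-iodohex-3-ene
Product: 3 [(Z)-hex-3-en-1-yl]triphenylphosphonium iodide
Conditions: PPh3, MeCN, reflux
Reagents that add atoms: triphenylphosphine, c1ccc(cc1)P(c1ccccc1)c1ccccc1
Why: SN2 quaternisation of PPh3 by a primary iodide is the standard entry to a Wittig salt.

Step 3
Reactants: 4 3-(trimethylsilyl)prop-2-ynal
Product: 6 (S)-1-(trimethylsilyl)hex-5-en-1-yn-3-ol, via borinate ester 5 (not isolated)
Conditions: (−)-Ipc2B(allyl) (from (+)-α-pinene), Et2O/pentane, −78 °C; then ethanolamine, rt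
Reagents that add atoms: (−)-B-allyldiisopinocampheylborane, C=CCB([C@@H]1C[C@@H]2C[C@H]([C@H]1C)C2(C)C)[C@@H]1C[C@@H]2C[C@H]([C@H]1C)C2(C)C
Why: In this Brown asymmetric allylboration the closed chair transition state of this reagent enantiomer should deliver allyl to the Si face of the ynal and set C14 (S), and the non-oxidative, weakly basic work-up spares the C–SiMe3 bond.

Step 4
Reactants: 6 (S)-1-(trimethylsilyl)hex-5-en-1-yn-3-ol
Product: 7 (S)-3-(tert-butyldimethylsilyloxy)-1-(trimethylsilyl)hex-5-en-1-yne
Conditions: TBSCl, imidazole, DMF, rt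
Reagents that add atoms: tert-butyldimethylsilyl chloride, CC(C)(C)[Si](C)(C)Cl
Why: Standard silylation of a secondary propargylic alcohol forms no bond at C14, so the stereocentre is kept.

Step 5
Reactants: 7 (S)-3-(tert-butyldimethylsilyloxy)-1-(trimethylsilyl)hex-5-en-1-yne
Product: 9 (S)-3-(tert-butyldimethylsilyloxy)-5-(trimethylsilyl)pent-4-ynal, via secondary ozonide 8 (not isolated)
Conditions: O3, CH2Cl2, −78 °C (Sudan III end point); PPh3, −78 °C → rt
Reagents that add atoms: ozone, [O-][O+]=O
Why: In this ozonolysis with reductive work-up the terminal alkene should react far faster than the silyl-capped alkyne, which gives the C16 aldehyde.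

Step 6
Reactants: 3 [(Z)-hex-3-en-1-yl]triphenylphosphonium iodide; 9 (S)-3-(tert-butyldimethylsilyloxy)-5-(trimethylsilyl)pent-4-ynal
Product: 11 (S,5Z,8Z)-3-(tert-butyldimethylsilyloxy)-1-(trimethylsilyl)undeca-5,8-dien-1-yne, via phosphorus ylide 10 (not isolated)
Conditions: 3, NaHMDS, THF, −78 → 0 °C; then 9, −78 °C → rt
Reagents that add atoms: none
Why: A Z-selective Wittig olefination of a non-stabilised ylide under lithium-free conditions should set the C16=C17 Z-alkene kinetically, and the low temperature suppresses β-elimination of the silyloxy group.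

Step 7
Reactants: 11 (S,5Z,8Z)-3-(tert-butyldimethylsilyloxy)-1-(trimethylsilyl)undeca-5,8-dien-1-yne
Product: 12 (S,5Z,8Z)-3-(tert-butyldimethylsilyloxy)undeca-5,8-dien-1-yne (C12–C22)
Conditions: K2CO3 (cat.), MeOH, rt
Reagents that add atoms: none
Why: Base-catalysed methanolysis cleaves the alkynyl C–SiMe3 bond selectively, while the O–TBS ether is stable to these conditions.

Step 8
Reactants: 13 prop-2-yn-1-ol
Product: 15 (E)-3-(Bpin)prop-2-en-1-ol, via borate ether 14 (not isolated)
Conditions: HBpin (2.2 equiv), Cp2ZrHCl (cat.), Et3N (cat.), neat, 60 °C; aqueous work-up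
Reagents that add atoms: pinacolborane, [H]B1OC(C)(C)C(C)(C)O1
Why: In this zirconocene-catalysed syn-hydroboration of a terminal alkyne, the first equivalent of HBpin masks the hydroxyl as a labile borate and the second should add anti-Markovnikov to give the E-alkenylboronate.

Step 9
Reactants: 15 (E)-3-(Bpin)prop-2-en-1-ol
Product: 16 [(1R,2R)-2-(Bpin)cyclopropyl]methanol
Conditions: Et2Zn, CH2I2, DME, CH2Cl2, −10 °C; (4S,5S)-2-butyl-N,N,N′,N′-tetramethyl-1,3,2-dioxaborolane-4,5-dicarboxamide; 15, −10 °C → rt; aq NH4Cl (no peroxide work-up)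
Reagents that add atoms: diiodomethane, ICI
Why: In the Charette asymmetric Simmons–Smith cyclopropanation the zinc alkoxide binds the chiral dioxaborolane, which directs the methylene (C9) to one alkene face and sets C8 and C10, and the E-geometry is translated stereospecifically into the trans ring.

Step 10
Reactants: 16 [(1R,2R)-2-(Bpin)cyclopropyl]methanol
Product: 17 (1R,2R)-2-(Bpin)cyclopropane-1-carbaldehyde
Conditions: TEMPO (cat.), PhI(OAc)2, CH2Cl2, rt
Reagents that add atoms: none
Why: The TEMPO/oxoammonium oxidation stops at the aldehyde in anhydrous medium, tolerates the C–B bond, and does not enolise the cyclopropyl aldehyde.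

Step 11
Reactants: 12 (S,5Z,8Z)-3-(tert-butyldimethylsilyloxy)undeca-5,8-dien-1-yne; 17 (1R,2R)-2-(Bpin)cyclopropane-1-carbaldehyde
Product: 20 C8–C22 allylic alcohol (12E,16Z,19Z; free C11-OH, C14-OTBS, Bpin on C8; C8, C10, C11, C14 arranged as in the target), via alkenylborane 18 (not isolated), via alkenylzinc 19 (not isolated)
Conditions: 12, Cy2BH (from BH3·SMe2, cyclohexene), toluene, 0 °C → rt; Me2Zn, −78 °C; (−)-MIB (cat.); 17, −30 → 0 °C; aq NH4Cl
Reagents that add atoms: none
Why: This is an Oppolzer-type catalytic asymmetric alkenylzinc addition in which syn-hydroboration of the terminal alkyne (faster than that of the internal Z-alkenes) fixes the 12E geometry, B→Zn exchange proceeds with retention, and the (−)-amino alcohol–zinc catalyst should deliver the alkenyl group to the Si face of 17 and set C11.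

Step 12
Reactants: 20 C8–C22 allylic alcohol
Product: 21 C8–C22 cyclopropyl pinacol boronate with C11-OTBS and C14-OTBS
Conditions: TBSOTf, 2,6-lutidine, CH2Cl2, −78 °C
Reagents that add atoms: tert-butyldimethylsilyl triflate, CC(C)(C)[Si](C)(C)OS(=O)(=O)C(F)(F)F
Why: Low-temperature silylation in the presence of a hindered base should protect the hindered C11 carbinol without ionising this allylic, cyclopropylcarbinyl position.

Step 13
Reactants: 22 but-3-yn-1-ol
Product: 23 but-3-yn-1-yl N,N-diisopropylcarbamate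
Conditions: iPr2NC(O)Cl, Et3N, CH2Cl2, reflux
Reagents that add atoms: N,N-diisopropylcarbamoyl chloride, CC(C)N(C(C)C)C(=O)Cl
Why: O-Carbamoylation of a primary alcohol installs the directing and leaving group needed at C7.

Step 14
Reactants: 23 but-3-yn-1-yl N,N-diisopropylcarbamate; 24 (3-bromopropoxy)(tert-butyl)dimethylsilane
Product: 25 7-(tert-butyldimethylsilyloxy)hept-3-yn-1-yl N,N-diisopropylcarbamate
Conditions: nBuLi, THF, −78 °C; 24, DMPU, NaI (cat.), −78 °C → rt
Reagents that add atoms: none
Why: In this acetylide alkylation (SN2) the alkyne C–H is by far the most acidic site, and the hindered carbamate resists nBuLi and the acetylide.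

Step 15
Reactants: 25 7-(tert-butyldimethylsilyloxy)hept-3-yn-1-yl N,N-diisopropylcarbamate
Product: 26 (Z)-7-(tert-butyldimethylsilyloxy)hept-3-en-1-yl N,N-diisopropylcarbamate (C1–C7)
Conditions: H2 (1 atm), Lindlar catalyst, quinoline, EtOAc, rt
Reagents that add atoms: none
Why: Lindlar semihydrogenation adds H2 in a syn manner and should give the C4=C5 Z-alkene.

Step 16
Reactants: 26 (Z)-7-(tert-butyldimethylsilyloxy)hept-3-en-1-yl N,N-diisopropylcarbamate; 21 C8–C22 cyclopropyl pinacol boronate
Product: 30 C1–C22 secondary alcohol (7R,8R,10R,11S,14S; free C7-OH, TBS ethers at C1, C11, C14), via lithiated carbamate 27 (not isolated), via boronate complex 28 (not isolated), via homologated boronic ester 29 (not isolated)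
Conditions: 26, sBuLi, (−)-sparteine, Et2O, −78 °C; 21 in Et2O, −78 °C; MgBr2·OEt2, −78 °C → reflux; then aq NaOH, H2O2, THF, 0 °C
Reagents that add atoms: hydrogen peroxide, OO
Why: sBuLi/(−)-sparteine removes the pro-S hydrogen at C7 of 26 (Hoppe asymmetric lithiation) to give the configurationally stable (S)-carbenoid 27, which adds to the boron of 21 with retention to give boronate complex 28. On warming with MgBr2 the cyclopropyl carbon C8 migrates from boron to C7 anti to the departing carbamate (Matteson-type 1,2-metallate rearrangement, i.e. lithiation–borylation), which forms C7–C8 with inversion at C7 and retention at C8, and H2O2/NaOH then replaces boron by OH with retention. No ring is closed in this step. The only new stereocentre, C7 (R), is fixed by the diamine independently of the stereocentres of 21, while C8, C10, C11 and C14 are untouched. The step needs lithiation next to oxygen rather than allylic deprotonation at C6 or C3, which the complex-induced proximity effect of the carbamate carbonyl at −78 °C secures, and it needs carbon rather than oxygen migration, which the good migratory aptitude of the sp2-like cyclopropyl carbon and the MgBr2 activation of the leaving group favour. The strong base never meets 21, so its skipped diene and silyl ethers see only the boron-selective carbenoid.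

Step 17
Reactants: 30 C1–C22 secondary alcohol
Product: 31 C1,C7-diol with C11-OTBS and C14-OTBS
Conditions: HF·pyridine, pyridine, THF, 0 °C (stopped after loss of one silyl group)
Reagents that add atoms: none
Why: This selective desilylation relies on sterics, since the unhindered primary C1 TBS ether should be cleaved much faster than the two secondary allylic TBS ethers, and the pyridine buffer protects the ionisable C11 position.

Step 18
Reactants: 31 C1,C7-diol
Product: 32 (4Z)-7-hydroxy seco acid with C11-OTBS and C14-OTBS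
Conditions: TEMPO (cat.), PhI(OAc)2, MeCN/pH 7 buffer, 0 °C → rt
Reagents that add atoms: water, O
Why: The TEMPO/PhI(OAc)2 oxidation in aqueous medium takes the primary alcohol through the aldehyde hydrate to the acid and should leave the hindered secondary C7 carbinol, the alkenes and the silyl ethers alone.

Step 19
Reactants: 32 (4Z)-7-hydroxy seco acid
Product: 34 bis-TBS ether of the target lactone, via mixed anhydride 33 (not isolated)
Conditions: 2,4,6-Cl3C6H2COCl, Et3N, THF, rt; slow addition to DMAP, toluene, 80 °C, high dilution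
Reagents that add atoms: none
Why: In the Yamaguchi lactonisation the C7 hydroxyl attacks the DMAP-activated acyl group under high dilution, the C4=C5 Z-alkene brings the chain ends together for closure of the eight-membered ring, and C7 is retained because only the acyl C–O bond is formed.

Step 20
Reactants: 34 bis-TBS ether of the target lactone
Product: 35 target (7R,8R,10R,11S,14S; 4Z,12E,16Z,19Z)
Conditions: HF·pyridine (excess), pyridine, THF, 0 °C → rt
Reagents that add atoms: none
Why: Buffered fluoride desilylation should free C11-OH and C14-OH without opening the lactone or ionising the allylic cyclopropylcarbinyl position.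

Compound list
1 | (Z)-hex-3-en-1-ol | CC/C=C\CCO | starting material
2 | (Z)-1-iodohex-3-ene | CC/C=C\CCI | intermediate
3 | [(Z)-hex-3-en-1-yl]triphenylphosphonium iodide | CC/C=C\CC[P+](c1ccccc1)(c1ccccc1)c1ccccc1.[I-] | intermediate
4 | 3-(trimethylsilyl)prop-2-ynal | C[Si](C)(C)C#CC=O | starting material
5 | diisopinocampheylborinate ester of 6 | C=CC[C@H](OB([C@@H]1C[C@@H]2C[C@H]([C@H]1C)C2(C)C)[C@@H]1C[C@@H]2C[C@H]([C@H]1C)C2(C)C)C#C[Si](C)(C)C | intermediate
6 | (S)-1-(trimethylsilyl)hex-5-en-1-yn-3-ol | C=CC[C@H](O)C#C[Si](C)(C)C | intermediate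
7 | (S)-3-(tert-butyldimethylsilyloxy)-1-(trimethylsilyl)hex-5-en-1-yne | C=CC[C@H](O[Si](C)(C)C(C)(C)C)C#C[Si](C)(C)C | intermediate
8 | secondary ozonide (1,2,4-trioxolane) of 7 | C1OC(OO1)C[C@H](O[Si](C)(C)C(C)(C)C)C#C[Si](C)(C)C | intermediate
9 | (S)-3-(tert-butyldimethylsilyloxy)-5-(trimethylsilyl)pent-4-ynal | O=CC[C@H](O[Si](C)(C)C(C)(C)C)C#C[Si](C)(C)C | intermediate
10 | [(Z)-hex-3-en-1-ylidene]triphenylphosphorane | CC/C=C\CC=P(c1ccccc1)(c1ccccc1)c1ccccc1 | intermediate
11 | (S,5Z,8Z)-3-(tert-butyldimethylsilyloxy)-1-(trimethylsilyl)undeca-5,8-dien-1-yne | CC/C=C\C/C=C\C[C@H](O[Si](C)(C)C(C)(C)C)C#C[Si](C)(C)C | intermediate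
12 | (S,5Z,8Z)-3-(tert-butyldimethylsilyloxy)undeca-5,8-dien-1-yne | CC/C=C\C/C=C\C[C@H](O[Si](C)(C)C(C)(C)C)C#C | intermediate
13 | prop-2-yn-1-ol | C#CCO | starting material
14 | O-Bpin borate ether of 15 | CC1(C)OB(OC/C=C/B2OC(C)(C)C(C)(C)O2)OC1(C)C | intermediate
15 | (E)-3-(Bpin)prop-2-en-1-ol | OC/C=C/B1OC(C)(C)C(C)(C)O1 | intermediate
16 | [(1R,2R)-2-(Bpin)cyclopropyl]methanol | OC[C@@H]1C[C@H]1B1OC(C)(C)C(C)(C)O1 | intermediate
17 | (1R,2R)-2-(Bpin)cyclopropane-1-carbaldehyde | O=C[C@@H]1C[C@H]1B1OC(C)(C)C(C)(C)O1 | intermediate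
18 | (E)-alkenyl(dicyclohexyl)borane from 12 | CC/C=C\C/C=C\C[C@H](O[Si](C)(C)C(C)(C)C)/C=C/B(C1CCCCC1)C1CCCCC1 | intermediate
19 | (E)-alkenyl(methyl)zinc from 18 | CC/C=C\C/C=C\C[C@H](O[Si](C)(C)C(C)(C)C)/C=C/[Zn]C | intermediate
20 | C8–C22 allylic alcohol, C11-OH free, C14-OTBS, Bpin on C8 | CC/C=C\C/C=C\C[C@H](O[Si](C)(C)C(C)(C)C)/C=C/[C@H](O)[C@@H]1C[C@H]1B1OC(C)(C)C(C)(C)O1 | intermediate
21 | C8–C22 cyclopropyl pinacol boronate, C11-OTBS, C14-OTBS | CC/C=C\C/C=C\C[C@H](O[Si](C)(C)C(C)(C)C)/C=C/[C@H](O[Si](C)(C)C(C)(C)C)[C@@H]1C[C@H]1B1OC(C)(C)C(C)(C)O1 | intermediate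
22 | but-3-yn-1-ol | C#CCCO | starting material
23 | but-3-yn-1-yl N,N-diisopropylcarbamate | C#CCCOC(=O)N(C(C)C)C(C)C | intermediate
24 | (3-bromopropoxy)(tert-butyl)dimethylsilane | BrCCCO[Si](C)(C)C(C)(C)C | starting material
25 | 7-(tert-butyldimethylsilyloxy)hept-3-yn-1-yl N,N-diisopropylcarbamate | CC(C)N(C(C)C)C(=O)OCCC#CCCCO[Si](C)(C)C(C)(C)C | intermediate
26 | (Z)-7-(tert-butyldimethylsilyloxy)hept-3-en-1-yl N,N-diisopropylcarbamate | CC(C)N(C(C)C)C(=O)OCC/C=C\CCCO[Si](C)(C)C(C)(C)C | intermediate
27 | (S)-α-lithiated carbamate (as its sparteine complex) | [Li][C@H](OC(=O)N(C(C)C)C(C)C)C/C=C\CCCO[Si](C)(C)C(C)(C)C | intermediate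
28 | lithium boronate (ate) complex of 27 and 21 | CC/C=C\C/C=C\C[C@H](O[Si](C)(C)C(C)(C)C)/C=C/[C@H](O[Si](C)(C)C(C)(C)C)[C@@H]1C[C@H]1[B-]1(OC(C)(C)C(C)(C)O1)[C@H](OC(=O)N(C(C)C)C(C)C)C/C=C\CCCO[Si](C)(C)C(C)(C)C.[Li+] | intermediate
29 | C7 secondary pinacol boronic ester (Bpin where 30 has OH) | CC/C=C\C/C=C\C[C@H](O[Si](C)(C)C(C)(C)C)/C=C/[C@H](O[Si](C)(C)C(C)(C)C)[C@@H]1C[C@H]1[C@H](B1OC(C)(C)C(C)(C)O1)C/C=C\CCCO[Si](C)(C)C(C)(C)C | intermediate
30 | C1–C22 alcohol, C7-OH free, TBS ethers at C1, C11, C14 | CC/C=C\C/C=C\C[C@H](O[Si](C)(C)C(C)(C)C)/C=C/[C@H](O[Si](C)(C)C(C)(C)C)[C@@H]1C[C@H]1[C@H](O)C/C=C\CCCO[Si](C)(C)C(C)(C)C | intermediate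
31 | C1,C7-diol, C11-OTBS, C14-OTBS | CC/C=C\C/C=C\C[C@H](O[Si](C)(C)C(C)(C)C)/C=C/[C@H](O[Si](C)(C)C(C)(C)C)[C@@H]1C[C@H]1[C@H](O)C/C=C\CCCO | intermediate
32 | (4Z)-7-hydroxy seco acid, C11-OTBS, C14-OTBS | CC/C=C\C/C=C\C[C@H](O[Si](C)(C)C(C)(C)C)/C=C/[C@H](O[Si](C)(C)C(C)(C)C)[C@@H]1C[C@H]1[C@H](O)C/C=C\CCC(=O)O | intermediate
33 | 2,4,6-trichlorobenzoic mixed anhydride of 32 | CC/C=C\C/C=C\C[C@H](O[Si](C)(C)C(C)(C)C)/C=C/[C@H](O[Si](C)(C)C(C)(C)C)[C@@H]1C[C@H]1[C@H](O)C/C=C\CCC(=O)OC(=O)c1c(Cl)cc(Cl)cc1Cl | intermediate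
34 | bis-TBS ether of the target lactone | CC/C=C\C/C=C\C[C@H](O[Si](C)(C)C(C)(C)C)/C=C/[C@H](O[Si](C)(C)C(C)(C)C)[C@@H]1C[C@H]1[C@H]1C/C=C\CCC(=O)O1 | intermediate
35 | target lactone (7R,8R,10R,11S,14S; 4Z,12E,16Z,19Z) | CC/C=C\C/C=C\C[C@H](O)/C=C/[C@H](O)[C@@H]1C[C@H]1[C@H]1C/C=C\CCC(=O)O1 | target

Total step count: 20. Longest linear sequence: 12 steps (steps 3–7, 11, 12, 16–20), counted from 4.

Steps most likely to fail

Step 16. Capture of the bulky, diamine-bound carbenoid by the substituted cyclopropylboronate may be slow or reversible, and allylic deprotonation may compete during the long lithiation. Either process would erode conversion and C7 selectivity. The fallback separates the creation of the C7 stereocentre from the fragment union. Setting out from 26, the sparteine-mediated lithiation is quenched with Me3SnCl to give the (S)-α-(trimethylstannyl) carbamate F1, which can be purified and checked for enantiomeric purity. Tin–lithium exchange (nBuLi, Et2O, −78 °C, retention) then releases the smaller, diamine-free carbenoid within minutes and without excess base. Compound 21 is added, and rearrangement and oxidation as in the main route come back at 30.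

Step 11. Hydroboration may lose chemoselectivity against the skipped diene, boron-to-zinc exchange of the hindered γ-silyloxy alkenylborane may stall, and facial control at C11 may be poor. Setting out from 12, hydrozirconation (Cp2ZrHCl, THF) and iodinolysis should give the (E)-vinyl iodide F2. Nozaki–Hiyama–Kishi coupling of F2 with 17 (CrCl2, cat. NiCl2, DMF) forms the same C11–C12 bond without borane or dialkylzinc. It should give 20 together with its C11 epimer F3, and the two are separated by chromatography. F3 is recycled by Dess–Martin oxidation to the enone F4 and Luche reduction back to the separable pair, so the sequence comes back at 20.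

Step 9. Methylene transfer to the electron-poor alkenylboronate may be sluggish, the two boron centres may exchange ligands, and enantiofacial control may drop. Setting out from 13, radical hydrostannation (Bu3SnH, AIBN) gives (E)-3-(tributylstannyl)prop-2-en-1-ol F5, a more electron-rich alkene without a second boron. Cyclopropanation with the same (4S,5S)-ligand should give the trans-2-(tributylstannyl)cyclopropylmethanol F6. Two equivalents of nBuLi (THF, −78 → 0 °C) form the alkoxide and, by tin–lithium exchange with retention, the configurationally stable cyclopropyllithium. Quenching with iPrOBpin comes back at 16.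

Further compounds
F1 | step 16 | (S,Z)-7-(tert-butyldimethylsilyloxy)-1-(trimethylstannyl)hept-3-en-1-yl N,N-diisopropylcarbamate | C[Sn](C)(C)[C@H](OC(=O)N(C(C)C)C(C)C)C/C=C\CCCO[Si](C)(C)C(C)(C)C
F2 | step 11 | (S,1E,5Z,8Z)-3-(tert-butyldimethylsilyloxy)-1-iodoundeca-1,5,8-triene | CC/C=C\C/C=C\C[C@H](O[Si](C)(C)C(C)(C)C)/C=C/I
F3 | step 11 | C11 epimer of 20 | CC/C=C\C/C=C\C[C@H](O[Si](C)(C)C(C)(C)C)/C=C/[C@@H](O)[C@@H]1C[C@H]1B1OC(C)(C)C(C)(C)O1
F4 | step 11 | C11 enone derived from F3 | CC/C=C\C/C=C\C[C@H](O[Si](C)(C)C(C)(C)C)/C=C/C(=O)[C@@H]1C[C@H]1B1OC(C)(C)C(C)(C)O1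
F5 | step 9 | (E)-3-(tributylstannyl)prop-2-en-1-ol | OC/C=C/[Sn](CCCC)(CCCC)CCCC
F6 | step 9 | trans-2-(tributylstannyl)cyclopropylmethanol, spatial arrangement as in 16 | OC[C@@H]1C[C@H]1[Sn](CCCC)(CCCC)CCCC
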